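As planner of the next run of this flask, I have to choose which change to charge, so I want one number that ranks the changes.

    solid substrate ⇌ dissolved substrate, rate k1*(cs1 - [dissolved substrate]) while solid is left; crystals form when [dissolved substrate] > cs1 (cs1 = 38 mM, k1 = 1.69 × 10⁻⁵ s⁻¹)
    dissolved substrate + partner → target (k2 = 9.18 × 10⁻⁴ L mol⁻¹ s⁻¹)
    2 dissolved substrate → side product (k3 = 3.25 × 10⁻⁴ L mol⁻¹ s⁻¹)
    solid product ⇌ target, rate k4*(cs4 - [target]) while solid is left; crystals form when [target] > cs4 (cs4 = 8.7 mM, k4 = 9.32 × 10⁻⁴ s⁻¹)
    target ⇌ isomer of the product (K5 = 0.460, k5 = 1.01 × 10⁻⁵ s⁻¹)
    2 solid substrate → self-condensation product (k6 = 3.12 × 10⁻⁷ L mol⁻¹ s⁻¹)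
    solid reagent ⇌ partner, rate k7*(cs7 - [partner]) while solid is left; crystals form when [partner] > cs7 (cs7 = 17 mM, k7 = 4.47 × 10⁻⁴ s⁻¹)

solid substrate 0.050 M; solid reagent 1.05 equiv; time 3.0 d

- a species is counted by the solid substrate in it: one side product or self-condensation product counts as two
- amounts and yields of target count solid product too
- a doubled species enters its step squared and goes two at a time
- given per volume of solution although it is solid: solid substrate, solid product, solid reagent
- at the start none of the solid substrate is in solution
- at the start none of the solid reagent is in solution
- run time (flask): 3.0 d

- west: doubling the solubility in step 7, all else as stated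
- north-west: doubling the solubility in step 4, all else as stated
- south-east: doubling the dissolution coefficient of step 7, all else as stated
- north-east: doubling the solubility in step 1, all else as stated

1. how much target and solid product together there is at 3.0 d, in percent of the solid substrate charged
2. the change that raises the amount of target and solid product together at 3.0 d, in percent of the solid substrate charged most ("none" if none brings more than 2 percentage points) (west / north-west / south-east / north-east / none)
3. amount of target and solid product together at 3.0 d, in percent of the solid substrate charged, after west

Dissolved substrate, A, leaves by two paths: with partner to target, or with itself to side product. The ratio of these two uses, the selectivity factor, is L/A, where L, the even-split level, is the coupling constant times the partner concentration over twice the dimerisation constant. While solid reagent lasts I hold the partner at its solubility because step 7 can supply 3939% against 333% for step 1, which puts L at 24.0 mM.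

While solid substrate lasts, A sits on a plateau p where dissolving matches use, which gives 15.2 mM, and a share L/(L+p) of what passes becomes target. Once the solid is gone, integrating that share as A falls from p gives L·ln(1 + p/L) in closed form. Together these make 33.1 mM of target, isomer still counted in it. The isomer relaxes with a half-life of 0.250 d, shorter than the run time of 3.0 d, so with solid product present and dissolved target at its solubility I take off 4.00 mM, the equilibrium constant times the product solubility, and reckon 58.2%.

Now the changes. West doubles L to 48.0 mM, lowers the plateau to 11.5 mM, makes 41.3 mM and so gives 74.7%. Filling the solution leaves 18.5 mM of partner in the solid, less than that coupling needs, so I expect the partner to sag late and take my figure as on the high side. North-east raises the plateau to 26.0 mM and makes 29.1 mM. North-west doubles the isomer I take off, and south-east moves neither L nor p in this reckoning. I charge west.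

The forecast gives 57.5% (54% to 61%), chooses west and puts that change at 70% (65% to 74%), lower than my west figure. Its ground is that “Doubling the partner's solubility speeds the coupling”.

The simulation gives 57.3%, chooses west with a gain of 13 percentage points, and reaches 70.7%.

At 3.00 d this flask holds 1.06 mM of dissolved substrate, much less than L, and coupling uses it 23 times as fast as the side path. At 3.00 d in the neighbour flask with 0.630 equiv of solid reagent, solid reagent stands at 0% and partner at 4.12 mM, so L there is 5.83 mM against 3.66 mM of dissolved substrate, a ratio of 1.59, with side product at 37.8%.

The constants are assumed; what happens was integrated by code.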